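**Retrosynthetic overview**
1. The acid is unmasked and the acetate installed last (tert-butyl ester cleavage, acetylation of the tertiary alcohol). Ring locants: C1 ketone carbon, C2=C3 alkene, C4 oxygen-bearing quaternary carbon, C5 pentenyl-bearing CH.
2. Key disconnection: the two ring bonds flanking the alkene, C1–C2 and C3–C4, are cut together. This opens the only ring to an acyclic (S)-2-pentenyl-3-oxo Weinreb amide (C1–C5–C4 with both side chains) and a cis-vinylene 1,2-dianion. The dianion is delivered by cis-1,2-bis(trimethylstannyl)ethene through two tin–lithium exchanges in one flask.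
3. Enabling feature: in the five-membered ring the unsubstituted cis C2=C3 unit is bonded on both sides to oxygen-bearing carbons, ketone C1 and tertiary carbinol C4. These stand 1,3 to each other across C5, so C1–C5–C4 is a 3-oxo acid skeleton with two acceptor carbons, and the two CH termini of the C2 unit are equivalent.
4. The oxo amide comes from an Evans syn aldol of N-[(Z)-hept-4-enoyl]oxazolidinone with tert-butyl 9-oxononanoate (from oleic acid), then aminolysis and oxidation. The aldol sets C5, and C5 sets C4 by chelation in the key step.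
5. Ring order: one ring only, the cyclopentenone. It is closed in the key step at its final oxidation level.

Key step: step 8

Remark: oleic acid, (Z)-hept-4-enoic acid, (S)-4-benzyloxazolidin-2-one, acetylene and hexamethylditin are taken as purchasable; Me4Sn is volatile and toxic, so the tin steps need closed handling.

Step 1
Reactants: 1 oleic acid
Product: 2 tert-butyl (9Z)-octadec-9-enoate
Conditions: Cl3CC(=NH)OtBu, BF3·OEt2 (cat.), cyclohexane/CH2Cl2, rt
Reagents that add atoms: tert-butyl 2,2,2-trichloroacetimidate, CC(C)(C)OC(=N)C(Cl)(Cl)Cl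
Why: Acid-catalysed imidate esterification transfers a tert-butyl cation to the carboxylic acid and leaves the alkene untouched.

Step 2
Reactants: 2 tert-butyl (9Z)-octadec-9-enoate
Product: 4 tert-butyl 9-oxononanoate, via secondary ozonide 3 (not isolated)
Conditions: O3, CH2Cl2, −78 °C; then PPh3, −78 °C to rt
Reagents that add atoms: ozone, [O-][O+]=O
Why: Ozonolysis with reductive work-up (Criegee mechanism) cleaves the only C=C bond into two aldehydes that differ enough in polarity to be separated.

Step 3
Reactants: 5 (Z)-hept-4-enoic acid; 6 (S)-4-benzyl-1,3-oxazolidin-2-one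
Product: 8 (4S)-4-benzyl-3-[(4Z)-hept-4-enoyl]-1,3-oxazolidin-2-one, via mixed pivalic anhydride 7 (not isolated)
Conditions: tBuCOCl, Et3N, THF, −20 °C; then 6, LiCl, −20 °C to rt
Reagents that add atoms: none
Why: Mixed-anhydride N-acylation of an Evans oxazolidinone needs no strong base, so the Z-alkene should not move or isomerise.

Step 4
Reactants: 8 (4S)-4-benzyl-3-[(4Z)-hept-4-enoyl]-1,3-oxazolidin-2-one; 4 tert-butyl 9-oxononanoate
Product: 11 tert-butyl (9R,10S,12Z)-10-{[(4S)-4-benzyl-2-oxo-1,3-oxazolidin-3-yl]carbonyl}-9-hydroxypentadec-12-enoate, via Z-boron enolate 9 (not isolated), via boron aldolate 10 (not isolated)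
Conditions: Bu2BOTf, Et3N, CH2Cl2, −78 to 0 °C; 4, −78 to 0 °C; then H2O2, MeOH, aq NaH2PO4/Na2HPO4 (pH 7), 0 °C
Reagents that add atoms: none
Why: Evans syn aldol reaction, in which the Z-boron enolate reacts through a chair Zimmerman–Traxler transition state on the face away from the benzyl group, setting C10 as S (the later ring C5) and C9 as R (erased in step 6).

Step 5
Reactants: 11 the syn aldol imide
Product: 12 tert-butyl (9R,10S,12Z)-9-hydroxy-10-[methoxy(methyl)carbamoyl]pentadec-12-enoate
Conditions: MeONHMe·HCl, AlMe3, THF/CH2Cl2, −20 to 0 °C; aq potassium sodium tartrate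
Reagents that add atoms: N,O-dimethylhydroxylamine hydrochloride, CNOC.Cl
Why: Weinreb aminolysis with the aluminium amide is assisted by the free 3-hydroxyl group and attacks the activated imide carbonyl, while the hindered tert-butyl ester should stay intact at this temperature.

Step 6
Reactants: 12 the hydroxy Weinreb amide
Product: 13 tert-butyl (10S,12Z)-10-[methoxy(methyl)carbamoyl]-9-oxopentadec-12-enoate
Conditions: Dess–Martin periodinane, CH2Cl2, 0 °C to rt; short silica plug
Reagents that add atoms: none
Why: Dess–Martin oxidation is close to neutral, and allylic 1,3-strain in the tertiary amide disfavours enolisation through C10, so this centre should hold.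

Step 7
Reactants: 14 acetylene; 15 hexamethylditin
Product: 16 (Z)-1,2-bis(trimethylstannyl)ethene
Conditions: Pd(PPh3)4 (cat.), dioxane, 14 (1 atm), 60 °C, dark
Reagents that add atoms: none
Why: Palladium-catalysed distannylation of an alkyne (Sn–Sn oxidative addition to zerovalent palladium, syn insertion, reductive elimination) puts both tin atoms on the same side and fixes the cis geometry.

Step 8
Reactants: 16 (Z)-1,2-bis(trimethylstannyl)ethene; 13 the (S)-3-oxo Weinreb amide
Product: 21 tert-butyl 8-[(1S,5S)-1-hydroxy-4-oxo-5-[(2Z)-pent-2-en-1-yl]cyclopent-2-en-1-yl]octanoate, via cis-stannylvinyllithium 17 (not isolated), via stannylvinyl lithium alkoxide 18 (not isolated), via dilithiated allylic alkoxide 19 (not isolated), via cyclic tetrahedral adduct 20 (not isolated)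
Conditions: 16, MeLi·LiBr (1.0 equiv), THF, −78 °C; 13 in Et2O, −78 °C; MeLi·LiBr (1.1 equiv), −78 to −40 °C; aq NH4Cl
Reagents that add atoms: none
Why: Proposed new method: MeLi cleaves one C–Sn bond of 16 with retention to give 17, which adds to the C9 ketone of 13 (new C3–C4 bond) to give alkoxide 18; a second MeLi cleaves the remaining, alkoxide-flanked C–Sn bond, and the cis-vinyllithium 19 attacks the Weinreb carbonyl (new C1–C2 bond) to give the chelated adduct 20, which releases the enone only on quench. The closest known reaction types are stepwise tin–lithium exchange of cis-1,2-distannylalkenes, generation of dilithiated cis-3-stannylallyl alcohols, chelation-controlled organometal addition to 2-alkyl-3-oxo amides and Parham-type anionic cyclisation onto Weinreb amides; their merger into a [3+2] annulation of a 3-oxo amide is new. The cyclopentene ring closes in a 5-exo-trig mode (sp2 carbanion onto the exocyclic C=O), which only the cis geometry held by 16 allows. The new stereocentre C4 is set in the first addition by the existing C5 centre: lithium bridges the ketone and amide oxygens in a six-membered chelate and the nucleophile enters anti to the pentenyl chain, which places oxygen cis and the ester chain trans to that chain, also the more stable arrangement at the epimerisable C5. The step needs ketone-over-amide and addition-over-enolisation selectivity in the first stage and exchange-over-addition selectivity in the second: allylic 1,3-strain keeps the C5–H bond out of conjugation, the hindered amide and the tert-butyl ester are slow acceptors at −78 °C, and because the two CH termini of 16 are equivalent an inverted order of the two additions would give the same ring.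

Step 9
Reactants: 21 the 4-hydroxycyclopentenone tert-butyl ester
Product: 22 tert-butyl 8-[(1S,5S)-1-acetoxy-4-oxo-5-[(2Z)-pent-2-en-1-yl]cyclopent-2-en-1-yl]octanoate
Conditions: Ac2O, 4-dimethylaminopyridine, Et3N, CH2Cl2, rt
Reagents that add atoms: acetic anhydride, CC(=O)OC(C)=O
Why: Nucleophilic-catalysis acylation through the N-acetylpyridinium ion is the standard way to esterify tertiary alcohols, and loss of AcOH across C4–C5 is blocked because it would give an antiaromatic cyclopentadienone.

Step 10
Reactants: 22 the acetoxy tert-butyl ester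
Product: 23 8-[(1S,5S)-1-acetoxy-4-oxo-5-[(2Z)-pent-2-en-1-yl]cyclopent-2-en-1-yl]octanoic acid (target)
Conditions: CF3CO2H/CH2Cl2 (1:4), 0 °C to rt
Reagents that add atoms: none
Why: Acidolysis of the tert-butyl ester (E1 loss of isobutene) should spare the tertiary acetate, because a cation at C4 would be conjugated with the electron-poor enone and is strongly destabilised.

**Compound list**
1 | oleic acid | CCCCCCCC/C=C\CCCCCCCC(=O)O | starting material
2 | tert-butyl (9Z)-octadec-9-enoate | CCCCCCCC/C=C\CCCCCCCC(=O)OC(C)(C)C | intermediate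
3 | secondary ozonide of 2 (1,2,4-trioxolane, isomer mixture) | CCCCCCCCC1OOC(CCCCCCCC(=O)OC(C)(C)C)O1 | intermediate
4 | tert-butyl 9-oxononanoate | O=CCCCCCCCC(=O)OC(C)(C)C | intermediate
5 | (Z)-hept-4-enoic acid | CC/C=C\CCC(=O)O | starting material
6 | (S)-4-benzyl-1,3-oxazolidin-2-one | O=C1N[C@@H](Cc2ccccc2)CO1 | starting material
7 | mixed pivalic anhydride of 5 | CC/C=C\CCC(=O)OC(=O)C(C)(C)C | intermediate
8 | (4S)-4-benzyl-3-[(4Z)-hept-4-enoyl]-1,3-oxazolidin-2-one | CC/C=C\CCC(=O)N1[C@@H](Cc2ccccc2)COC1=O | intermediate
9 | Z-boron enolate of 8 (dibutylboryl) | CC/C=C\C/C=C(\OB(CCCC)CCCC)N1[C@@H](Cc2ccccc2)COC1=O | intermediate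
10 | boron aldolate (O-dibutylboryl derivative of 11) | CC/C=C\C[C@@H]([C@H](OB(CCCC)CCCC)CCCCCCCC(=O)OC(C)(C)C)C(=O)N1[C@@H](Cc2ccccc2)COC1=O | intermediate
11 | tert-butyl (9R,10S,12Z)-10-{[(4S)-4-benzyl-2-oxo-1,3-oxazolidin-3-yl]carbonyl}-9-hydroxypentadec-12-enoate | CC/C=C\C[C@@H]([C@H](O)CCCCCCCC(=O)OC(C)(C)C)C(=O)N1[C@@H](Cc2ccccc2)COC1=O | intermediate
12 | tert-butyl (9R,10S,12Z)-9-hydroxy-10-[methoxy(methyl)carbamoyl]pentadec-12-enoate | CC/C=C\C[C@@H]([C@H](O)CCCCCCCC(=O)OC(C)(C)C)C(=O)N(C)OC | intermediate
13 | tert-butyl (10S,12Z)-10-[methoxy(methyl)carbamoyl]-9-oxopentadec-12-enoate | CC/C=C\C[C@@H](C(=O)CCCCCCCC(=O)OC(C)(C)C)C(=O)N(C)OC | intermediate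
14 | acetylene | C#C | starting material
15 | hexamethylditin | C[Sn](C)(C)[Sn](C)(C)C | starting material
16 | (Z)-1,2-bis(trimethylstannyl)ethene | C[Sn](C)(C)/C=C\[Sn](C)(C)C | intermediate
17 | cis-stannylvinyllithium, (Z)-2-(trimethylstannyl)ethenyllithium | [Li]/C=C\[Sn](C)(C)C | intermediate
18 | stannylvinyl lithium alkoxide (ketone adduct of 13, configuration as in 21) | CC/C=C\C[C@H](C(=O)N(C)OC)[C@@](CCCCCCCC(=O)OC(C)(C)C)(O[Li])/C=C\[Sn](C)(C)C | intermediate
19 | dilithiated allylic alkoxide (cis-vinyllithium from 18) | CC/C=C\C[C@H](C(=O)N(C)OC)[C@@](CCCCCCCC(=O)OC(C)(C)C)(O[Li])/C=C\[Li] | intermediate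
20 | cyclic tetrahedral adduct (dilithium salt, C1 configuration open) | CC/C=C\C[C@@H]1C(O[Li])(N(C)OC)C=C[C@]1(CCCCCCCC(=O)OC(C)(C)C)O[Li] | intermediate
21 | tert-butyl 8-[(1S,5S)-1-hydroxy-4-oxo-5-[(2Z)-pent-2-en-1-yl]cyclopent-2-en-1-yl]octanoate | CC/C=C\C[C@@H]1C(=O)C=C[C@]1(CCCCCCCC(=O)OC(C)(C)C)O | intermediate
22 | tert-butyl 8-[(1S,5S)-1-acetoxy-4-oxo-5-[(2Z)-pent-2-en-1-yl]cyclopent-2-en-1-yl]octanoate | CC/C=C\C[C@@H]1C(=O)C=C[C@]1(CCCCCCCC(=O)OC(C)(C)C)OC(C)=O | intermediate
23 | 8-[(1S,5S)-1-acetoxy-4-oxo-5-[(2Z)-pent-2-en-1-yl]cyclopent-2-en-1-yl]octanoic acid | CC/C=C\C[C@@H]1C(=O)C=C[C@]1(CCCCCCCC(=O)O)OC(C)=O | target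

Total step count: 10. Longest linear sequence: 8 steps (1, 2, 4, 5, 6, 8, 9, 10).

**Steps most likely to fail**

Step 8 (labelled step).
- What may go wrong: poor facial selectivity if lithium chelation is incomplete, enolisation of the oxo amide by the vinyllithium, or attack of the second MeLi on the amide before tin–lithium exchange.
- The fallback sets out from 13 and 16, comes back at 21, and uses isolated intermediates and known reactions.
- Reagent 17 is made from 16 as before and transmetalated with MgBr2·OEt2. It is added at −78 °C in CH2Cl2/Et2O to 13 that has been precomplexed with MgBr2·OEt2 (Cram-chelate Grignard addition).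
- Aqueous quench gives the isolated cis-stannylvinyl carbinol F1, which can be purified from its C9 epimer.
- Iododestannylation with I2 in CH2Cl2 at 0 °C, with retention, gives the cis-iodovinyl carbinol F2.
- Iodine–magnesium exchange with iPrMgCl·LiCl (two equivalents, −40 °C) followed by warming closes the ring by intramolecular Weinreb ketone synthesis to 21.

Step 9.
- What may go wrong: sluggish acyl transfer to the hindered tertiary alcohol, with base-induced retro-aldol ring opening competing.
- The fallback sets out from 20, the species present in the flask of step 8 before the quench, and comes back at 22.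
- Instead of NH4Cl, excess acetic anhydride is added at −78 °C and the mixture is warmed to 0 °C.
- The tertiary lithium alkoxide is far more nucleophilic than the neutral alcohol and is acetylated directly. The C1 oxygen is capped as well, giving the bis-acetylated adduct F3.
- Mild aqueous acid work-up hydrolyses the N,O-acetal acetate at C1 to the ketone, which gives 22 without passing through 21.

Step 10.
- What may go wrong: acid-induced loss of the tertiary acetate or migration of the side-chain alkene during ester cleavage.
- The fallback sets out from 21, comes back at 23, and reverses the order of the last two events.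
- CF3CO2H in CH2Cl2 cleaves the tert-butyl ester while C4 still carries the free alcohol, giving the hydroxy acid F4.
- Excess Ac2O with 4-dimethylaminopyridine in pyridine acetylates the alcohol and turns the acid into the mixed acetic anhydride F5.
- Stirring with aqueous THF hydrolyses only the anhydride and gives 23.

**Further compounds**
F1 | step 8 | cis-stannylvinyl carbinol, tert-butyl (9R,10S,12Z)-9-hydroxy-10-[methoxy(methyl)carbamoyl]-9-[(Z)-2-(trimethylstannyl)ethenyl]pentadec-12-enoate | CC/C=C\C[C@H](C(=O)N(C)OC)[C@@](CCCCCCCC(=O)OC(C)(C)C)(O)/C=C\[Sn](C)(C)C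
F2 | step 8 | cis-iodovinyl carbinol, tert-butyl (9R,10S,12Z)-9-hydroxy-9-[(Z)-2-iodoethenyl]-10-[methoxy(methyl)carbamoyl]pentadec-12-enoate | CC/C=C\C[C@H](C(=O)N(C)OC)[C@@](CCCCCCCC(=O)OC(C)(C)C)(O)/C=C\I
F3 | step 9 | bis-acetylated adduct (C4 acetate and C1 N,O-acetal acetate of 20) | CC/C=C\C[C@@H]1C(OC(C)=O)(N(C)OC)C=C[C@]1(CCCCCCCC(=O)OC(C)(C)C)OC(C)=O
F4 | step 10 | hydroxy acid, 8-[(1S,5S)-1-hydroxy-4-oxo-5-[(2Z)-pent-2-en-1-yl]cyclopent-2-en-1-yl]octanoic acid | CC/C=C\C[C@@H]1C(=O)C=C[C@]1(CCCCCCCC(=O)O)O
F5 | step 10 | mixed acetic anhydride of 23 | CC/C=C\C[C@@H]1C(=O)C=C[C@]1(CCCCCCCC(=O)OC(C)=O)OC(C)=O
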